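A flask cannot rest on the proposed steps while it holds E or L: E -> X has no return, and the exit from L leads back to E. The end state is therefore X, and a share read at 2.0 min is a matter of kinetic control, of which path took E first.

| setting | summer | theta | delta | eta | beta |
|---|---|---|---|---|---|
| E | 22 mM | 20 mM | 60 mM | 200 mM | 500 mM |
| remark | run made earlier |  |  |  |  |
| time |  | 2.0 min | 2.0 min | 2.0 min | 2.0 min |

- summer (time / s: X / %, L / %, E / %): 10.0: 8.9, 11.7, 79.1; 12.0: 10.8, 13.3, 75.7; 20.0: 16.4, 19.6, 64.7; 30.0: 21.6, 24.6, 53.3; 40.0: 27.4, 27.6, 44.9; 60.0: 35.3, 31.5, 33.7; 80.0: 40.9, 34.2, 25.8

(each reading ± 0.5 percentage points)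

- percent here means E units held: one L counts as two
- the numbers in the tables scatter by 0.5 percentage points (one standard deviation)
- steps that have been proposed: E -> X; 2 E <-> L
- "hardly changes" means that all values lie within two and a half points (for a concentration: within two and a half percent of the largest)

- share of X in all that became X or L for theta, delta, eta, beta, in this order
- the shape of the row from first to last (rises all the way / rises, then falls / falls all the way / falls, then rises / hardly changes)

**Q. Which quantity carries the row?**

The crossover charge,: the charge of E at which ring path and pair path draw E equally at the start. Above it, the pair path leads.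

**Q. Read it from the summer run.**

Ring constant: X gained from 20.0 s to 80.0 s, over the area under E, gives 0.00989 s⁻¹. Pair constant at that charge: L at 20.0 s, over the area under the squared fraction of E, gives 0.0147 s⁻¹. The pair path leads in the summer flask, and so the crossover, as a reading, is 14.8 mM.

**Q. And the share?**

Call a the charge over the crossover charge, and w the fraction of E surviving the ring path by itself, here 0.305. With u = a(1 − w), X as a fraction of the charge is ln(1 + u)/a, and the E left is w/(1 + u). That gives 58.2%, 35.9%, 17.9% and 9.59%. It falls all the way.

**Q. You dropped the way back from L. Safe?**

Not wholly. Summer L still climbs from 31.5% to 34.2% in the last interval, but a net rise does not tell how large the way back is. L that reopens returns E, and part of that E goes on to X, so my row leans low.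

The forecast gives 60%, 38%, 19%, 11%, falls all the way, above my row at beta, on the ground that “Slow L reopening feeds X”.

The flasks give 60.3%, 38.4%, 20.1%, 11.6%: falls all the way.

    E → X (k = 0.0101 s⁻¹)
    2 E ⇌ L (K = 389 M⁻¹, k = 0.339 M⁻¹ s⁻¹)

What would overturn this row is the time of reading. Theta, charged at 1.35 crossover charges, shows 60.3% at 2.00 min, but read at 20.0 min it shows 85.7%; the early reading is the main reason for the lower share, and accounts for 64% of what it lacks. Beta, charged at 33.7 crossover charges, shows the same lateness as its largest single effect: 11.6% at 2.00 min, 45.0% at 20.0 min.

The data were computed on assumed constants, noise included.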